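The constants used here come from no measurement, and the outcome is calculated.

In the first seconds of this flask, before much electrophile had arrived, I reckoned how the balance divided the acidic substrate, and I froze that division.

    acidic substrate + free base ⇌ protonated base + anion, settled at all times (K1 = 1.3)
    electrophile + anion → target (k2 = 0.50 M⁻¹ s⁻¹)
    2 acidic substrate → self-condensation product (k3 = 1.1 M⁻¹ s⁻¹)
    anion + capture agent → trapped intermediate (k4 = 0.47 M⁻¹ s⁻¹)
    free base → decomposed reagent (k5 = 0.0097 s⁻¹)

acidic substrate 0.13 M; free base 0.117 M; electrophile 0.195 M (fed, over 50 s); capture agent 6.50 mM; time 8.0 min; the fed solution adds 0.10 times the starting volume

- why nothing more happens at 8.0 min, or that something still does (the electrophile has run out first / all of the acidic substrate has reacted / it is still moving)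
- share of the acidic substrate used up at 8.0 min
- target at 8.0 min, in percent of the acidic substrate charged

- percent here means acidic substrate units held: one self-condensation product counts as two
- where a step has two of a species, its rate is k times that concentration squared, and two are used at each turn
- amounts are per litre of the starting volume; all of the dose is in the solution fed
- the reaction counts as stopped when no species that holds the acidic substrate changes by six tenths of a point or more over the second half of the time
- run time (flask): 8.0 min

I went down the time scales, fastest first. The balance came first, since it is kept at every moment. Solved on the charges, it gave [anion] = 0.0656 M, which is 50.5% of the charge. I named this part of the acidic substrate, held as anion at balance before any other step has run and out of reach of self-condensation, the sheltered share.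

The free part came next. It stood at 0.0644 M, so its first half-life by self-condensation was 7.06 s. The feed lasted 50 s, so self-condensation was well under way before the electrophile was in.

Electrophile is charged at more than the acidic substrate, but it is fed, so its concentration climbs from zero. The half-life of anion by step 2 is 7.11 s with the whole charge there at once, and that charge takes 50 s to arrive. The half-life of free base by step 5 alone was 1.2 min, longer than the feed. Loss of anion to the capture agent was the slowest rung, with a half-life by step 4 alone of 3.8 min.

As free substrate drains, the balance refills it from the anion, and the capture agent also draws on anion. So I committed to target somewhat below 50.5%, and no finer.

The forecast said: all of the acidic substrate has reacted, with 99.7% used up and target 40%. Its ground: “Self-condensation is fastest at the start, before much electrophile has been fed”. Its target stood 10 percentage points below my share.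

The simulation gave: all of the acidic substrate has reacted, with 99.9% used up and target 40.3%, so the forecast stood. Free base at 0.146 M moved that target by 5 points. I read 0.800 of target per unit of sheltered share in this flask. The neighbour flask held 0.20 M of free base, 1.54 equiv, with the other charges and the time unchanged. The same balance gave it [anion] = 0.0837 M, a sheltered share of 64.4%. Multiplied by 0.800, that reckoned 51.5% of target. The neighbour flask gave 53.1%.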